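The vessel held L from the start and took J at a steady rate over 1.0 h, and I wanted the length at the end, which is [Z] over the number of chains.

all flasks: L 0.20 mM
- cedar: J 0.022 M (fed, over 1.0 h); run made earlier
- oak: J 0.088 M (fed, over 1.0 h); run made earlier
- dawn: J 0.10 M (fed, over 1.0 h); time 1.0 h
- midnight: J 0.030 M (fed, over 1.0 h); time 1.0 h

- cedar (time / min: Z / %): 10.0: 0.8; 20.0: 2.8; 30.0: 4.9; 40.0: 7.8; 50.0: 11.1; 60.0: 15.1
- oak (time / min: Z / %): 5.00: 0.6; 8.00: 0.5; 12.0: 0.9; 20.0: 2.2; 40.0: 7.3; 60.0: 14.6

(each reading ± 0.3 percentage points)

- which of the two ends with the longer chains by the average number of monomer units in a chain (living and dead chains, two that joined counted as one) ("neither" if they lie within 10 %) (dawn / midnight / neither)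
- average number of monomer units in a chain (living and dead chains, two that joined counted as one) at the end, dawn
- average number of monomer units in a chain (living and dead chains, two that joined counted as one) at the end, midnight

- the average divides the monomer in chains by the number of chains, living and dead together; two radicals that join make one chain
- steps thought possible: 2 Q -> X; J + D -> Q + Z; L -> 2 D; J + Q -> Z + Q
- the earlier runs do not show the number of chains; that part of a forecast is a guess
- percentages count the whole charge, also what has not yet gone in

At 60.0 min cedar had reached 15.1 % and oak 14.6 % of their charges, a gap of 0.5 percentage points against a scatter of 0.3 points, though oak held 4.00 times the J of cedar. So I read the growth as pseudo-first-order in J and took one yield, 14.8 %, for dawn and midnight as well. With [L] and the time held, I assumed the number of chains did not follow the charge, so length went with the charge.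

I kept the length per molar of J charged, counted at one chain per L charged, s = yield / [L], which I reckoned as 742 M⁻¹. That gave me 74.2 for dawn and 22.3 for midnight, so dawn was longer. Both figures were low if part of the L stayed unspent, since that meant fewer chains.

The forecast, higher than my figures, said dawn, with 96 (70 to 170) and 29 (21 to 55), holding that “the radical level does not depend on J”.

The flask gave dawn: dawn 105, midnight 32.8.

    2 Q → X (k = 1.10 × 10⁷ M⁻¹ s⁻¹)
    J + D → Q + Z (k = 52000 M⁻¹ s⁻¹)
    L → 2 D (k = 1.10 h⁻¹)
    J + Q → Z + Q, rate k4*[Q]*[J] (k = 5.90 × 10⁶ M⁻¹ h⁻¹)

In midnight at 1.00 h, L had a half-life of 0.63 h by its breaking, shorter than the 2.7 h of J by growth. There 33 % of the L and 85 % of the J stood left, and s over the L spent gave 33.4. A neighbouring flask, midnight with 0.051 M of J, left 33 % of its L, so s gave 37.8 per L charged and 56.5 per L spent; its computed length was 54.6.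

(The runs were generated by integration for an exercise, and the scatter is random.)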